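Numbering is fixed first: compounds 1–32 as in the steps and the compound list. The rings are lettered A to G from the phloroglucinol end. In each ring, locant 1 is the carbon bonded to the oxygen that links it to the preceding ring; in ring A it is the carbon that carries the ether oxygen.

## Analysis of the target

The target 32 is a linear heptamer of benzene rings joined by six diaryl ether oxygens. It has eighteen free phenolic hydroxyls and no stereocentre, so nothing has to be controlled stereochemically. Ring A is a phloroglucinol unit etherified at A1. Rings B, D and F carry ether oxygens at positions 1 and 4 and hydroxyls at 3 and 5. Rings C and E are pentaoxygenated, with adjacent ether oxygens at positions 1 and 6, hydroxyls at 3, 4 and 5, and a single hydrogen at position 2. Ring G is a 3,4,5-trihydroxyphenyl ether. The free polyphenol is very electron-rich and is oxidised by air, fastest as a phenoxide, so all hydroxyls stay masked until the last step. The difficulty lies in the ether bonds: every ether oxygen has at least two ortho oxygen substituents, B4–O–C1 and D4–O–E1 have three, and no ring carries an electron-withdrawing group that would help a substitution. The strategy rests on ring B. B1, bonded to the ring A oxygen, sits between the hydrogens at B2 and B6, with hydroxyls at B3 and B5 and an oxygen at B4. This mirror-symmetric pattern is that of 3,5-dimethoxy-4H-pyran-4-one 8 with B1 in the place of the ring oxygen. Ring B can therefore be built around a carbon that already carries the ring A oxygen, and the crowded A1–O bond is made by alkylation instead of arylation.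

## Retrosynthetic reasoning

**Unmasking.** Target 32 is traced back to the octadecamethyl ether 31. Methyl is the only protecting group, so all building blocks can be bought or made as methoxyarenes and one Lewis-acid step ends the synthesis.

**Fragment union at C6–O–D1.** Compound 31 is cut between the oxygen on C6 and D1, giving the rings A–C phenol 20 and the rings D–G bromide 30. This cut splits the heptamer three to four. D1 lies between two hydrogens, so ring D can be the aryl halide, and the hindered oxygen on C6 only has to act as the nucleophile in a copper-catalysed Ullmann coupling.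

**Ring C by substitution and oxidation.** Phenol 20 goes back to aldehyde 18, and 18 to the rings A–B phenol 14 and the fluoroaldehyde 17, cutting B4–O–C1. The formyl group at C6 has two roles: it activates the fluorine-bearing C1 for nucleophilic aromatic substitution, and a Baeyer–Villiger oxidation then turns it into the C6 hydroxyl. Aldehyde 17 comes from the fluoroarene 15 by ortho-lithiation and formylation.

**Ring B, the key disconnection.** Phenol 14 is the desilylated form of 13. In 13 the bonds B1–B2 and B1–B6 are cut, which separates ring B into one carbon of the phosphonium salt 5 and the five carbons of pyranone 8. The forward reaction must add the ylide carbon to C2 of the silyl-activated pyranone, open the ring and close it again by an intramolecular Wittig reaction. The gain is that the A1–O–B1 ether, flanked by two methoxy groups on ring A, is not made by an arylation.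

**The two partners of the key step.** Salt 5 comes from the chloromethyl ether 3 and triphenylphosphine 4, and 3 from phenol 1 and bromochloromethane 2. Pyranone 8 comes from the bis-enaminone 7 by acid cyclisation, and 7 from ketone 6 by double aminomethylenation.

**Rings D–G.** Bromide 30 is cut at E6–O–F1 into phenol 24 and boronic acid 29, joined by a Chan–Lam coupling that leaves the D1 bromine untouched. Phenol 24 comes from aldehyde 22, made from bromophenol 21 and the same fluoroaldehyde 17 by the substitution and oxidation pair used for ring C. Boronic acid 29 comes from bromide 26, the Chan–Lam product of 21 and boronic acid 25.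

## Alternatives that were turned down

**Alternative 1:** Ring A is disconnected at A2–A3 and A5–A6. In the forward direction a double Claisen condensation joins the aryloxymalonate A2, which carries the permethylated rings B–G on its oxygen, to diethyl 3-oxopentanedioate A3 and gives the phloroglucinol diester A1.
- For it: the condensation type is classical for phloroglucinols, the ring A hydroxyls are born free, and the A1–O bond comes from alkylation of an unhindered B1 phenoxide. On precedent for the reaction type it is stronger than the chosen route.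
- Against it: ring A is the last of seven rings, so the whole B–G hexamer and its five hindered ethers must be made first by other chemistry. The uncertain step then runs on the most valuable compound.
- Mechanistically, A2 is a C–H acid; base converts it to an enolate whose ester groups are poor acceptors, while A3 can condense with itself. A1 also needs saponification and double decarboxylation before demethylation.
- Comparison: the chosen strategy uses the same idea of making the A1–O bond by alkylation but tests its uncertain step at the start, on two small and cheap compounds.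

**Alternative 2:** Ring C is disconnected at C2–C3. Thermolysis of the cyclobutenone A5 opens it to a dienylketene, which closes by six-electron electrocyclisation and tautomerises to the trimer A4, with C3 hydroxyl free and C6 oxygen silylated.
- For it: the ring expansion of 4-alkenylcyclobutenones is an established reaction type, and it delivers the hardest ring, the pentaoxygenated one, with every oxygen differentiated. On both points it is stronger than the chosen route.
- Against it: A5 requires the rings A–B phenol 14 first, so the A1–O–B1 problem is not solved. It also requires the vinyl ether of a hindered phenol and its alpha-metalation next to five methoxy groups that can direct lithiation elsewhere.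
- Step economy: addition to the four-membered ring, silylation, thermolysis, methylation and desilylation are five steps for one ring. The chosen route reaches the same ring from 14 in two steps (8 and 9) with a one-step building block.
- Comparison: the chosen strategy applies its ring synthesis where it removes an ether-forming problem; alternative 2 applies a better-known ring synthesis where a purchasable ring serves as well.

**Alternative 3:** Ring D is disconnected at D1–D2, D5–D6 and D4–D5. Heating the ethynyl ether A7 of the rings A–C phenol with the cyclobutenone A8 that carries rings E–G gives a vinylketene, a cycloaddition to the alkyne, a second ring opening and a six-electron closure, ending in the heptamer A6.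
- For it: this is the most convergent plan; a three-ring and a three-ring fragment meet while the central ring forms, and the regiochemistry of this benzannulation with alkynyl ethers is reliable. On convergence it is stronger than the chosen route.
- Against it: A7 and A8 each need a trimer made by other means, so four hindered ethers, A1–O–B1 among them, are still to be made. An aryl ethynyl ether of a very electron-rich hindered phenol and a 4-aryloxycyclobutenone are both delicate, multistep reagents, and the thermal step puts both advanced fragments at risk at once.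
- Comparison: the chosen route also joins a three-ring and a four-ring fragment, by a plain copper coupling at the unhindered D1, and keeps its one unprecedented step on simple material.

Key step: step 5

Remark on the chemistry: 5-fluoro-1,2,3-trimethoxybenzene 15 is taken as a purchasable fluoroarene, and all phenoxides and the final polyphenol are handled with exclusion of air.

## Route

**Step 1**
Reactants: 1 2,4,6-trimethoxyphenol; 2 bromochloromethane
Product: 3 2-(chloromethoxy)-1,3,5-trimethoxybenzene
Conditions: NaH, DMF, 0 °C; added slowly to 2 (15 equiv), 0 °C → rt; used crude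
Reagents that add atoms: none
Why: Williamson O-alkylation in which the phenoxide displaces bromide, the better leaving group of 2, by SN2; the large excess of 2 and the inverse addition hold back a second displacement to the bis(aryloxy)methane.

**Step 2**
Reactants: 3 2-(chloromethoxy)-1,3,5-trimethoxybenzene; 4 triphenylphosphine
Product: 5 [(2,4,6-trimethoxyphenoxy)methyl]triphenylphosphonium chloride
Conditions: toluene, 90 °C; salt filtered off
Reagents that add atoms: none
Why: Quaternisation of a phosphine by an alpha-chloro ether, the standard way to (aryloxymethyl)phosphonium salts; the salt should precipitate from toluene, which also frees it from neutral by-products of step 1.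

**Step 3**
Reactants: 6 1,3-dimethoxypropan-2-one
Product: 7 (1Z,4Z)-1,5-bis(dimethylamino)-2,4-dimethoxypenta-1,4-dien-3-one
Conditions: Me2NCH(OMe)2 (4 equiv), 100 °C, MeOH distilled off
Reagents that add atoms: N,N-dimethylformamide dimethyl acetal, COC(OC)N(C)C
Why: Enaminone formation by condensation of an amide acetal with both carbonyl-activated methylene groups; removing methanol drives it to the bis-adduct, and the alkene geometry does not matter for the next step.

**Step 4**
Reactants: 7 (1Z,4Z)-1,5-bis(dimethylamino)-2,4-dimethoxypenta-1,4-dien-3-one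
Product: 8 3,5-dimethoxy-4H-pyran-4-one
Conditions: 2 M aq. HCl, THF, 50 °C
Reagents that add atoms: water, O
Why: Established cyclisation of 1,5-bis(dimethylamino)penta-1,4-dien-3-ones to 4-pyranones: one enaminone is hydrolysed, the enol oxygen adds to the other in a conjugate addition–elimination, and dimethylamine is lost.

**Step 5**
Reactants: 5 [(2,4,6-trimethoxyphenoxy)methyl]triphenylphosphonium chloride; 8 3,5-dimethoxy-4H-pyran-4-one
Product: 13 triisopropyl[2,6-dimethoxy-4-(2,4,6-trimethoxyphenoxy)phenoxy]silane, via aryloxymethylene ylide 9 (not isolated), via silyloxypyrylium triflate 10 (not isolated), via pyranylphosphonium triflate 11 (not isolated), via ring-opened dienal ylide 12 (not isolated)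
Conditions: 5, NaN(SiMe3)2 (1.0 equiv), THF, −78 °C; 8, iPr3SiOTf (1.05 equiv), CH2Cl2, 0 °C; ylide added to the pyrylium salt at −78 °C; then NaN(SiMe3)2 (1.1 equiv), −78 → 40 °C
Reagents that add atoms: triisopropylsilyl trifluoromethanesulfonate, CC(C)[Si](C(C)C)(C(C)C)OS(=O)(=O)C(F)(F)F
Why: Proposed new method: iPr3SiOTf silylates the carbonyl oxygen of 8 to the 4-silyloxypyrylium triflate 10, the carbon of ylide 9 (the future B1) adds to C2 of this cation (the future B2) to give the 2H-pyranylphosphonium salt 11, and the second equivalent of NaN(SiMe3)2 removes its P–CH(OAr) proton. The 2H-pyran opens by a thermal six-electron electrocyclic reaction to the dienal ylide 12, in which the former C6 is an aldehyde carbon (the future B6) conjugated through the diene with the ylide. Ring B then closes by an intramolecular Wittig reaction, a 6-exo-trig attack of B1 on B6 that can also be read as a disrotatory six-electron closure of the phosphonium trienolate, and the oxaphosphetane loses Ph3PO, which carries off the former ring oxygen and leaves an aromatic ring with B4 as the silyl ether. Closure needs B1 and B4 cis across the B2=B3 bond; an opening that turns the bulky phosphorus-bearing carbon outward gives the other isomer first, but the push–pull character of 12 lowers the rotation barrier and the opening is reversible, so the reactive isomer is drained by the irreversible Wittig step. The closest known reaction types are the benzene synthesis from pyrylium salts and alkylidenephosphoranes and the C2 addition of carbon nucleophiles to 4-silyloxypyrylium ions made from 4-pyranones and silyl triflates; their combination on a 4-pyranone with an aryloxymethylene ylide has not been shown. No stereocentre remains, since the two of 11 are lost in the opening and the closure. The selectivity needed is attack at C2 and not at C4 or at silicon: C4 carries the iPr3SiO group between two methoxy groups, the triisopropylsilyl group is too hindered for transfer to the ylide carbon, and the mirror symmetry of 8 makes C2 and C6 the same.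

**Step 6**
Reactants: 13 triisopropyl[2,6-dimethoxy-4-(2,4,6-trimethoxyphenoxy)phenoxy]silane
Product: 14 2,6-dimethoxy-4-(2,4,6-trimethoxyphenoxy)phenol (rings A–B phenol)
Conditions: Bu4NF, THF (degassed), 0 °C; aq. NH4Cl
Reagents that add atoms: none
Why: Fluoride cleavage of an aryl silyl ether, driven by the strong Si–F bond and the good phenoxide leaving group; the short contact time at 0 °C and degassed solvent protect the electron-rich phenoxide.

**Step 7**
Reactants: 15 5-fluoro-1,2,3-trimethoxybenzene
Product: 17 6-fluoro-2,3,4-trimethoxybenzaldehyde, via aryllithium 16 (not isolated)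
Conditions: n-BuLi, THF, −78 °C; DMF, −78 °C → 0 °C; aq. NH4Cl
Reagents that add atoms: N,N-dimethylformamide, CN(C)C=O
Why: Directed ortho-metalation; the only two ring hydrogens of 15 are equivalent and lie between fluorine and methoxy, both ortho-directing, so a single aryllithium forms, is kept cold to avoid loss of LiF to an aryne, and is formylated by DMF.

**Step 8**
Reactants: 14 2,6-dimethoxy-4-(2,4,6-trimethoxyphenoxy)phenol; 17 6-fluoro-2,3,4-trimethoxybenzaldehyde
Product: 18 6-[2,6-dimethoxy-4-(2,4,6-trimethoxyphenoxy)phenoxy]-2,3,4-trimethoxybenzaldehyde (rings A–C aldehyde)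
Conditions: Cs2CO3, DMSO (degassed), 100 °C
Reagents that add atoms: none
Why: Nucleophilic aromatic substitution by addition–elimination; the ortho formyl group stabilises the Meisenheimer intermediate, fluoride is the best leaving group for this mechanism, and the caesium phenoxide in DMSO makes up for the two ortho methoxy groups of the nucleophile.

**Step 9**
Reactants: 18 6-[2,6-dimethoxy-4-(2,4,6-trimethoxyphenoxy)phenoxy]-2,3,4-trimethoxybenzaldehyde
Product: 20 6-[2,6-dimethoxy-4-(2,4,6-trimethoxyphenoxy)phenoxy]-2,3,4-trimethoxyphenol (rings A–C phenol), via aryl formate 19 (not isolated)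
Conditions: mCPBA (1.1 equiv), CH2Cl2, 0 °C; then Et3N, MeOH, rt
Reagents that add atoms: 3-chloroperbenzoic acid, O=C(OO)c1cccc(Cl)c1
Why: Baeyer–Villiger oxidation of an electron-rich benzaldehyde; in the Criegee intermediate the aryl group with ortho and para oxygen substituents migrates in preference to hydrogen, and the formate is removed by methanolysis; one equivalent of peracid at 0 °C limits attack on ring A.

**Step 10**
Reactants: 21 4-bromo-2,6-dimethoxyphenol; 17 6-fluoro-2,3,4-trimethoxybenzaldehyde
Product: 22 6-(4-bromo-2,6-dimethoxyphenoxy)-2,3,4-trimethoxybenzaldehyde (rings D–E aldehyde)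
Conditions: Cs2CO3, DMSO (degassed), 100 °C
Reagents that add atoms: none
Why: The same nucleophilic aromatic substitution as in step 8; no transition metal is present, so the C–Br bond at D1 is left for the fragment union.

**Step 11**
Reactants: 22 6-(4-bromo-2,6-dimethoxyphenoxy)-2,3,4-trimethoxybenzaldehyde
Product: 24 6-(4-bromo-2,6-dimethoxyphenoxy)-2,3,4-trimethoxyphenol (rings D–E phenol), via aryl formate 23 (not isolated)
Conditions: mCPBA (1.1 equiv), CH2Cl2, 0 °C; then Et3N, MeOH, rt
Reagents that add atoms: 3-chloroperbenzoic acid, O=C(OO)c1cccc(Cl)c1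
Why: Baeyer–Villiger oxidation as in step 9; the aryl bromide is inert to peracid and to methanolysis.

**Step 12**
Reactants: 21 4-bromo-2,6-dimethoxyphenol; 25 (3,4,5-trimethoxyphenyl)boronic acid
Product: 26 5-(4-bromo-2,6-dimethoxyphenoxy)-1,2,3-trimethoxybenzene (rings F–G bromide)
Conditions: Cu(OAc)2 (1 equiv), pyridine, 4 Å molecular sieves, CH2Cl2, dry air, rt
Reagents that add atoms: none
Why: Chan–Lam coupling; the aryl group passes from boron to a copper phenoxide, air takes the metal to trivalent copper, and C–O reductive elimination follows; the method accepts 2,6-disubstituted phenols and leaves the aryl bromide alone because no low-valent metal is present to insert into C–Br.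

**Step 13**
Reactants: 26 5-(4-bromo-2,6-dimethoxyphenoxy)-1,2,3-trimethoxybenzene
Product: 29 [3,5-dimethoxy-4-(3,4,5-trimethoxyphenoxy)phenyl]boronic acid, via aryllithium 27 (not isolated), via lithium triisopropoxyborate 28 (not isolated)
Conditions: B(OiPr)3, then n-BuLi, THF–toluene, −78 °C; 1 M aq. HCl, rt
Reagents that add atoms: triisopropyl borate, CC(C)OB(OC(C)C)OC(C)C; water, O
Why: Bromine–lithium exchange with trapping by the borate already in the flask, which is faster than ortho-lithiation of the methoxyarenes, followed by hydrolysis of the ate complex to the boronic acid.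

**Step 14**
Reactants: 24 6-(4-bromo-2,6-dimethoxyphenoxy)-2,3,4-trimethoxyphenol; 29 [3,5-dimethoxy-4-(3,4,5-trimethoxyphenoxy)phenyl]boronic acid
Product: 30 5-bromo-2-{2-[3,5-dimethoxy-4-(3,4,5-trimethoxyphenoxy)phenoxy]-3,4,5-trimethoxyphenoxy}-1,3-dimethoxybenzene (rings D–G bromide)
Conditions: Cu(OAc)2 (1 equiv), pyridine, 4 Å molecular sieves, CH2Cl2, dry air, rt; 29 in excess
Reagents that add atoms: none
Why: Chan–Lam coupling of the hindered phenol 24 with a boronic acid whose boron lies between two hydrogens; the oxidative room-temperature conditions keep the D1 bromine as the handle for step 15.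

**Step 15**
Reactants: 20 6-[2,6-dimethoxy-4-(2,4,6-trimethoxyphenoxy)phenoxy]-2,3,4-trimethoxyphenol; 30 rings D–G bromide
Product: 31 2-{4-[2-(4-{2-[3,5-dimethoxy-4-(3,4,5-trimethoxyphenoxy)phenoxy]-3,4,5-trimethoxyphenoxy}-3,5-dimethoxyphenoxy)-3,4,5-trimethoxyphenoxy]-3,5-dimethoxyphenoxy}-1,3,5-trimethoxybenzene (octadecamethyl ether of the target)
Conditions: CuI (20 mol%), picolinic acid (40 mol%), K3PO4, DMSO (degassed), 100 °C
Reagents that add atoms: none
Why: Ullmann diaryl ether synthesis with a ligand system suited to ortho-substituted phenols; the metal inserts into the unhindered D1–Br bond, so the crowded partner only serves as the nucleophile.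

**Step 16**
Reactants: 31 octadecamethyl ether of the target
Product: 32 2-{4-[2-(4-{2-[3,5-dihydroxy-4-(3,4,5-trihydroxyphenoxy)phenoxy]-3,4,5-trihydroxyphenoxy}-3,5-dihydroxyphenoxy)-3,4,5-trihydroxyphenoxy]-3,5-dihydroxyphenoxy}benzene-1,3,5-triol (CNP0292517.0)
Conditions: BBr3 (excess), CH2Cl2, −78 °C → rt; MeOH, then H2O; argon; reversed-phase purification
Reagents that add atoms: none
Why: Lewis-acid cleavage of aryl methyl ethers; BBr3 binds each methoxy oxygen and bromide attacks the methyl carbon by SN2, whereas the diaryl ether oxygens have no sp3 carbon to be attacked and should stay intact.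

## Compound list

1 | 2,4,6-trimethoxyphenol | COc1cc(OC)c(O)c(OC)c1 | starting material
2 | bromochloromethane | ClCBr | starting material
3 | 2-(chloromethoxy)-1,3,5-trimethoxybenzene | COc1cc(OC)c(OCCl)c(OC)c1 | intermediate
4 | triphenylphosphine | c1ccc(cc1)P(c1ccccc1)c1ccccc1 | starting material
5 | [(2,4,6-trimethoxyphenoxy)methyl]triphenylphosphonium chloride | COc1cc(OC)c(OC[P+](c2ccccc2)(c2ccccc2)c2ccccc2)c(OC)c1.[Cl-] | intermediate
6 | 1,3-dimethoxypropan-2-one | COCC(=O)COC | starting material
7 | (1Z,4Z)-1,5-bis(dimethylamino)-2,4-dimethoxypenta-1,4-dien-3-one | CN(C)/C=C(\OC)C(=O)C(/OC)=C/N(C)C | intermediate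
8 | 3,5-dimethoxy-4H-pyran-4-one | COC1=COC=C(OC)C1=O | intermediate
9 | [(2,4,6-trimethoxyphenoxy)methylidene]triphenylphosphorane (ylide) | COc1cc(OC)c(OC=P(c2ccccc2)(c2ccccc2)c2ccccc2)c(OC)c1 | intermediate
10 | 3,5-dimethoxy-4-(triisopropylsilyloxy)pyrylium trifluoromethanesulfonate | COc1c[o+]cc(OC)c1O[Si](C(C)C)(C(C)C)C(C)C.[O-]S(=O)(=O)C(F)(F)F | intermediate
11 | {[3,5-dimethoxy-4-(triisopropylsilyloxy)-2H-pyran-2-yl](2,4,6-trimethoxyphenoxy)methyl}triphenylphosphonium trifluoromethanesulfonate (mixture of diastereomers, both stereocentres lost later in the step) | COC1=COC(C(Oc2c(OC)cc(OC)cc2OC)[P+](c2ccccc2)(c2ccccc2)c2ccccc2)C(OC)=C1O[Si](C(C)C)(C(C)C)C(C)C.[O-]S(=O)(=O)C(F)(F)F | intermediate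
12 | (2Z,4E)-2,4-dimethoxy-3-(triisopropylsilyloxy)-6-(2,4,6-trimethoxyphenoxy)-6-(triphenylphosphoranylidene)hexa-2,4-dienal (geometry that closes) | O=C\C(OC)=C(O[Si](C(C)C)(C(C)C)C(C)C)/C(OC)=C\C(Oc1c(OC)cc(OC)cc1OC)=P(c1ccccc1)(c1ccccc1)c1ccccc1 | intermediate
13 | triisopropyl[2,6-dimethoxy-4-(2,4,6-trimethoxyphenoxy)phenoxy]silane | COc1cc(OC)c(Oc2cc(OC)c(O[Si](C(C)C)(C(C)C)C(C)C)c(OC)c2)c(OC)c1 | intermediate
14 | 2,6-dimethoxy-4-(2,4,6-trimethoxyphenoxy)phenol | COc1cc(OC)c(Oc2cc(OC)c(O)c(OC)c2)c(OC)c1 | intermediate
15 | 5-fluoro-1,2,3-trimethoxybenzene | COc1cc(F)cc(OC)c1OC | starting material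
16 | (6-fluoro-2,3,4-trimethoxyphenyl)lithium | [Li]c1c(F)cc(OC)c(OC)c1OC | intermediate
17 | 6-fluoro-2,3,4-trimethoxybenzaldehyde | O=Cc1c(F)cc(OC)c(OC)c1OC | intermediate
18 | 6-[2,6-dimethoxy-4-(2,4,6-trimethoxyphenoxy)phenoxy]-2,3,4-trimethoxybenzaldehyde | COc1cc(OC)c(Oc2cc(OC)c(Oc3cc(OC)c(OC)c(OC)c3C=O)c(OC)c2)c(OC)c1 | intermediate
19 | 6-[2,6-dimethoxy-4-(2,4,6-trimethoxyphenoxy)phenoxy]-2,3,4-trimethoxyphenyl formate | COc1cc(OC)c(Oc2cc(OC)c(Oc3cc(OC)c(OC)c(OC)c3OC=O)c(OC)c2)c(OC)c1 | intermediate
20 | 6-[2,6-dimethoxy-4-(2,4,6-trimethoxyphenoxy)phenoxy]-2,3,4-trimethoxyphenol | COc1cc(OC)c(Oc2cc(OC)c(Oc3cc(OC)c(OC)c(OC)c3O)c(OC)c2)c(OC)c1 | intermediate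
21 | 4-bromo-2,6-dimethoxyphenol | COc1cc(Br)cc(OC)c1O | starting material
22 | 6-(4-bromo-2,6-dimethoxyphenoxy)-2,3,4-trimethoxybenzaldehyde | COc1cc(Br)cc(OC)c1Oc1cc(OC)c(OC)c(OC)c1C=O | intermediate
23 | 6-(4-bromo-2,6-dimethoxyphenoxy)-2,3,4-trimethoxyphenyl formate | COc1cc(Br)cc(OC)c1Oc1cc(OC)c(OC)c(OC)c1OC=O | intermediate
24 | 6-(4-bromo-2,6-dimethoxyphenoxy)-2,3,4-trimethoxyphenol | COc1cc(Br)cc(OC)c1Oc1cc(OC)c(OC)c(OC)c1O | intermediate
25 | (3,4,5-trimethoxyphenyl)boronic acid | COc1cc(B(O)O)cc(OC)c1OC | starting material
26 | 5-(4-bromo-2,6-dimethoxyphenoxy)-1,2,3-trimethoxybenzene | COc1cc(Br)cc(OC)c1Oc1cc(OC)c(OC)c(OC)c1 | intermediate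
27 | [3,5-dimethoxy-4-(3,4,5-trimethoxyphenoxy)phenyl]lithium | [Li]c1cc(OC)c(Oc2cc(OC)c(OC)c(OC)c2)c(OC)c1 | intermediate
28 | lithium triisopropoxy[3,5-dimethoxy-4-(3,4,5-trimethoxyphenoxy)phenyl]borate | [Li+].CC(C)O[B-](OC(C)C)(OC(C)C)c1cc(OC)c(Oc2cc(OC)c(OC)c(OC)c2)c(OC)c1 | intermediate
29 | [3,5-dimethoxy-4-(3,4,5-trimethoxyphenoxy)phenyl]boronic acid | OB(O)c1cc(OC)c(Oc2cc(OC)c(OC)c(OC)c2)c(OC)c1 | intermediate
30 | 5-bromo-2-{2-[3,5-dimethoxy-4-(3,4,5-trimethoxyphenoxy)phenoxy]-3,4,5-trimethoxyphenoxy}-1,3-dimethoxybenzene | COc1cc(Br)cc(OC)c1Oc1cc(OC)c(OC)c(OC)c1Oc1cc(OC)c(Oc2cc(OC)c(OC)c(OC)c2)c(OC)c1 | intermediate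
31 | octadecamethyl ether of the target (name in step 15) | COc1cc(OC)c(Oc2cc(OC)c(Oc3cc(OC)c(OC)c(OC)c3Oc3cc(OC)c(Oc4cc(OC)c(OC)c(OC)c4Oc4cc(OC)c(Oc5cc(OC)c(OC)c(OC)c5)c(OC)c4)c(OC)c3)c(OC)c2)c(OC)c1 | intermediate
32 | CNP0292517.0 (name in step 16) | Oc1cc(O)c(Oc2cc(O)c(Oc3cc(O)c(O)c(O)c3Oc3cc(O)c(Oc4cc(O)c(O)c(O)c4Oc4cc(O)c(Oc5cc(O)c(O)c(O)c5)c(O)c4)c(O)c3)c(O)c2)c(O)c1 | target

## Step count and least certain steps

Total: 16 steps. Longest linear sequence: 8 steps (1, 2, 5, 6, 8, 9, 15, 16, or equally 3, 4, 5, 6, 8, 9, 15, 16).

**Step 5 (key step, proposed new method).** The likely failures are transfer of the silyl group from the pyrylium ion to the ylide, addition at C2 without the ring opening that must follow, and failure of the opened dienal to reach the geometry in which B1 and B6 can meet, so that hydrolysis on work-up only returns the pyranone. Fallback by known chemistry: it sets out from 1 and 21 and comes back at 14. Bromophenol 21 is benzylated (BnBr, K2CO3) to 2-(benzyloxy)-5-bromo-1,3-dimethoxybenzene F1. Phenol 1 is coupled with F1 at the unhindered C–Br bond under the Ullmann conditions of step 15 to give 2-[4-(benzyloxy)-3,5-dimethoxyphenoxy]-1,3,5-trimethoxybenzene F2. Hydrogenolysis (H2, 10% Pd/C, EtOAc) then gives 14.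

**Step 1.** A second displacement on the reactive chloromethyl ether by phenoxide would give the formaldehyde diaryl acetal, and moisture would hydrolyse the product. Fallback from 1 back to 3: alkylation of 1 with chloromethyl methyl sulfide (NaH, NaI, DMF) gives 1,3,5-trimethoxy-2-[(methylsulfanyl)methoxy]benzene F3. Treatment with SO2Cl2 in CH2Cl2 at −78 °C, with cyclohexene present to trap the sulfenyl chloride, converts F3 into 3 through the chlorosulfonium ion.

**Step 8 (and its twin, step 10).** Slow addition of the doubly ortho-substituted phenoxide to a fluoride that carries a para methoxy group, with oxidative decay of the phenoxide at the temperature required. Fallback from 14 back to 18, and in the same way from 21 to 22: 5-bromo-1,2,3-trimethoxybenzene F4 is formylated (Cl2CHOMe, TiCl4, CH2Cl2, 0 °C) to 6-bromo-2,3,4-trimethoxybenzaldehyde F5. Phenol 14 is then coupled with F5 by copper catalysis (CuI, picolinic acid, K3PO4, DMSO), where the ortho formyl group helps the metal insertion. For 21 the chemoselectivity between its own bromine and that of F5 would be the weak point.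

**Step 9.** Electrophilic oxidation of ring A, a phloroglucinol trimethyl ether, by the peracid in competition with the Baeyer–Villiger reaction. Fallback from 14 back to 20, which brings the C6 oxygen in with the building block so that ring A never meets a peracid. 2,3,4-Trimethoxyphenol F6 is brominated ortho to the hydroxyl (NBS, cat. iPr2NH, CH2Cl2) to 6-bromo-2,3,4-trimethoxyphenol F7 and benzylated to 2-(benzyloxy)-1-bromo-3,4,5-trimethoxybenzene F8. Ullmann coupling of 14 with F8 gives the benzyl ether F9 of phenol 20, and hydrogenolysis (H2, 10% Pd/C) gives 20.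

**Step 15.** Slow insertion into the electron-rich C–Br bond, binding of the catalyst by the polyether, and reductive loss of bromine from 30 before coupling. Fallback from 30 back to 31: bromine–lithium exchange and borylation as in step 13 turn 30 into the rings D–G boronic acid F10, which is joined to phenol 20 by a Chan–Lam coupling as in step 14.

**Step 16.** Incomplete cleavage of some of the eighteen methyl ethers and oxidative loss of the free polyphenol during isolation. Fallback from 31 back to 32: after the BBr3 treatment the crude product is acetylated in the same flask (Ac2O, pyridine) to the octadecaacetate F11. F11 is stable to air and can be purified on silica; it is then deacetylated under argon by acid-catalysed methanolysis (HCl in MeOH) to 32.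

## Further compounds

F1 | step 5 | 2-(benzyloxy)-5-bromo-1,3-dimethoxybenzene | COc1cc(Br)cc(OC)c1OCc1ccccc1
F2 | step 5 | 2-[4-(benzyloxy)-3,5-dimethoxyphenoxy]-1,3,5-trimethoxybenzene | COc1cc(OC)c(Oc2cc(OC)c(OCc3ccccc3)c(OC)c2)c(OC)c1
F3 | step 1 | 1,3,5-trimethoxy-2-[(methylsulfanyl)methoxy]benzene | COc1cc(OC)c(OCSC)c(OC)c1
F4 | step 8 | 5-bromo-1,2,3-trimethoxybenzene | COc1cc(Br)cc(OC)c1OC
F5 | step 8 | 6-bromo-2,3,4-trimethoxybenzaldehyde | O=Cc1c(Br)cc(OC)c(OC)c1OC
F6 | step 9 | 2,3,4-trimethoxyphenol | COc1ccc(O)c(OC)c1OC
F7 | step 9 | 6-bromo-2,3,4-trimethoxyphenol | COc1cc(Br)c(O)c(OC)c1OC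
F8 | step 9 | 2-(benzyloxy)-1-bromo-3,4,5-trimethoxybenzene | COc1cc(Br)c(OCc2ccccc2)c(OC)c1OC
F9 | step 9 | 2-{4-[2-(benzyloxy)-3,4,5-trimethoxyphenoxy]-3,5-dimethoxyphenoxy}-1,3,5-trimethoxybenzene | COc1cc(OC)c(Oc2cc(OC)c(Oc3cc(OC)c(OC)c(OC)c3OCc3ccccc3)c(OC)c2)c(OC)c1
F10 | step 15 | (4-{2-[3,5-dimethoxy-4-(3,4,5-trimethoxyphenoxy)phenoxy]-3,4,5-trimethoxyphenoxy}-3,5-dimethoxyphenyl)boronic acid | OB(O)c1cc(OC)c(Oc2cc(OC)c(OC)c(OC)c2Oc2cc(OC)c(Oc3cc(OC)c(OC)c(OC)c3)c(OC)c2)c(OC)c1
F11 | step 16 | octadecaacetate of the target | CC(=O)Oc1cc(OC(C)=O)c(Oc2cc(OC(C)=O)c(Oc3cc(OC(C)=O)c(OC(C)=O)c(OC(C)=O)c3Oc3cc(OC(C)=O)c(Oc4cc(OC(C)=O)c(OC(C)=O)c(OC(C)=O)c4Oc4cc(OC(C)=O)c(Oc5cc(OC(C)=O)c(OC(C)=O)c(OC(C)=O)c5)c(OC(C)=O)c4)c(OC(C)=O)c3)c(OC(C)=O)c2)c(OC(C)=O)c1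
A1 | alternative 1 | diethyl 2,4,6-trihydroxy-5-(aryloxy)benzene-1,3-dicarboxylate, aryl being the permethylated rings B–G bonded through B1 | CCOC(=O)c1c(O)c(C(=O)OCC)c(O)c(Oc2cc(OC)c(Oc3cc(OC)c(OC)c(OC)c3Oc3cc(OC)c(Oc4cc(OC)c(OC)c(OC)c4Oc4cc(OC)c(Oc5cc(OC)c(OC)c(OC)c5)c(OC)c4)c(OC)c3)c(OC)c2)c1O
A2 | alternative 1 | diethyl 2-(aryloxy)propanedioate with the same permethylated rings B–G aryl group | CCOC(=O)C(Oc1cc(OC)c(Oc2cc(OC)c(OC)c(OC)c2Oc2cc(OC)c(Oc3cc(OC)c(OC)c(OC)c3Oc3cc(OC)c(Oc4cc(OC)c(OC)c(OC)c4)c(OC)c3)c(OC)c2)c(OC)c1)C(=O)OCC
A3 | alternative 1 | diethyl 3-oxopentanedioate | CCOC(=O)CC(=O)CC(=O)OCC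
A4 | alternative 2 | rings A–C trimer with C3 hydroxyl free and C6 oxygen as triethylsilyl ether | COc1cc(OC)c(Oc2cc(OC)c(Oc3cc(O)c(OC)c(OC)c3O[Si](CC)(CC)CC)c(OC)c2)c(OC)c1
A5 | alternative 2 | 4-{1-[2,6-dimethoxy-4-(2,4,6-trimethoxyphenoxy)phenoxy]ethenyl}-2,3-dimethoxy-4-(triethylsilyloxy)cyclobut-2-en-1-one (racemic) | C=C(Oc1c(OC)cc(Oc2c(OC)cc(OC)cc2OC)cc1OC)C1(O[Si](CC)(CC)CC)C(OC)=C(OC)C1=O
A6 | alternative 3 | heptamer with D5 hydroxyl free, D3 as ethyl ether and all other hydroxyls as methyl ethers | COc1cc(OC)c(Oc2cc(OC)c(Oc3cc(OC)c(OC)c(OC)c3Oc3cc(OCC)c(Oc4cc(OC)c(OC)c(OC)c4Oc4cc(OC)c(Oc5cc(OC)c(OC)c(OC)c5)c(OC)c4)c(O)c3)c(OC)c2)c(OC)c1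
A7 | alternative 3 | ethynyl ether of the rings A–C phenol | C#COc1c(OC)c(OC)c(OC)cc1Oc1c(OC)cc(Oc2c(OC)cc(OC)cc2OC)cc1OC
A8 | alternative 3 | 4-aryloxy-3-ethoxycyclobut-2-en-1-one, aryl being the permethylated rings E–G bonded through E1 (racemic) | CCOC1=CC(=O)C1Oc1cc(OC)c(OC)c(OC)c1Oc1cc(OC)c(Oc2cc(OC)c(OC)c(OC)c2)c(OC)c1
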